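# Proposed synthesis of (R,6Z,10E,12Z,15Z)-1-(2,6-dihydroxy-4-methoxyphenyl)-9-hydroxyoctadeca-6,10,12,15-tetraen-1-one (27)

## The problem

Compound 27 is an unbranched C18 chain whose C1 is a ketone on a 2,6-dihydroxy-4-methoxyphenyl ring. No ring has to be built, so the task is chain assembly with four alkenes (6Z, 10E, 12Z, 15Z) and one carbinol at C9. C9 (R) is the only stereocentre and is remote from every other functional group. It can neither be induced by nor control anything else, so it must come from a reagent- or catalyst-controlled step and then be carried through without ionisation. Three alkenes are Z, so each has to arise from a stereospecific step (syn reduction of an alkyne, or a purchased Z alkene) and never be exposed to equilibrating conditions. The fragile parts are the (10E,12Z)-dienyl carbinol (acid gives a pentadienyl cation), the doubly allylic C14 methylene (autoxidation) and the free, very electron-rich resorcinol ring (oxidants, electrophiles). The diene should therefore appear last, in a neutral medium, after the phenol protecting groups are gone. The feature that opens the route is that the C1 carbonyl and C6 are separated by exactly four methylenes, C2–C5. An aryl ketone carrying a four-carbon tether that ends in a radical is what β-scission of a 1-arylcyclopentan-1-oxyl radical gives. C1–C5 can thus come from cyclopentanone, and the C5 radical can be trapped by an alkyne acceptor whose triple bond later becomes the C6 Z alkene.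

## Retrosynthesis

**27 from 26 (no C–C bond cut).** The 12Z alkene is traced back to the triple bond of enyne 26. A conjugated alkyne can be reduced cis by a zinc couple that leaves isolated alkenes, the ketone and free hydroxyls alone. The sensitive (E,Z)-diene is then created in the very last step under neutral conditions. The forward step only has to stop at the alkene.

**26 from 20 and 25 (C11–C12).** Cutting the sp2–sp bond by a Sonogashira coupling divides the molecule into the (E)-iodoalkene 20 (C1–C11, with the stereocentre and the head group) and the C7 enyne 25 (C12–C18, with 15Z already present). The neighbouring cuts at C12–C13 or C13–C14 would leave a skipped diyne or several alkynes to be reduced together. The coupling must keep the E geometry and tolerate free phenols and a free carbinol.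

**25 from 22 and 23 (C13–C14), 22 from 21.** The enyne comes from alkynylation of the allylic bromide 22 with silylacetylene 23. The bromide comes from the commercial Z alcohol 21, which supplies the 15Z geometry. The forward steps must avoid allylic transposition.

**20 from 19, 19 from 17 (functional-group changes at C10–C11).** The phenol and carbinol protecting groups are removed at the iodoalkene stage (19 to 20). An iodo-substituted allylic carbinol resists acid, whereas the later enyne and diene carbinols would ionise. The (E)-iodoalkene 19 comes from the terminal alkyne 17 by syn-hydrostannylation and iodolysis. Hydrozirconation is avoided because the ketone is already present. The bulky silyl ether at C9 is kept up to this point to steer the tin to C11.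

**17 from 15, 15 from 14 (alkyne adjustments).** The terminal alkyne 17 is unmasked from the silyl-capped alkyne of 15. The 6Z alkene of 15 comes from semihydrogenation of diyne 14 while the C10 alkyne is shielded by its triisopropylsilyl cap. The forward reduction has to distinguish the two triple bonds and stop at the alkene.

**14 from 5 and 12 (C5–C6 cut, C1–C5 reconnected to a ring).** This is the key simplification. The alternative is acylation of the arene with a preformed 6-alkynoyl chain, which needs a separate chain synthesis and an sp3–sp coupling. Here the reconnection lets cyclopentanone deliver C1–C5, and the ketone and the C5–C6 bond are formed in one operation. The precursors are the achiral carbinol 5 and the alkynyl sulfone 12, which holds C6–C11 and the stereocentre. The forward step must cut a ring bond of the alkoxyl radical, trap the C5 radical at the sulfonylalkyne only, and leave C9 untouched.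

**5 from 2 and 3 (aryl–C1), 2 from 1.** The aryl–carbinol bond comes from addition of the aryllithium of bis-acetal 2 to cyclopentanone 3. The methoxymethyl ethers of 2, made from 1, direct lithiation to the carbon between them and are later lost in dilute acid. The forward step must beat enolisation of the ketone.

**12 from 11, 11 from 9, 9 from 8, 8 from 6 and 7 (C–S, O–Si, C8–C9).** The sulfone is reached by sulfenylation and oxidation of the terminal alkyne of 9, the silyl ether of 8. Diynol 8 arises by enantioselective propargylation of ynal 6 with allenylboronate 7. This one bond formation sets C9 and delivers both triple bonds differentiated (one capped, one free).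

## Roads not taken

**Alternative 1: late enzymatic 9R-oxygenation.** The cut is the C9–O bond. The all-cis tetraenyl ketone A1 would be oxidised by a 9R-lipoxygenase under air, which removes hydrogen from C11, adds oxygen at C9 and moves the 9,10-alkene to 10E to give hydroperoxide A2. Mild reduction of the O–O bond then gives 27.
- Merits: it is by far the shortest road, needs no protecting groups and takes regio- and stereocontrol from the enzyme.
- Weak points: such enzymes recognise a fatty-acid head group, and an aryl ketone head is an unknown substrate. Three doubly allylic methylenes (C8, C11, C14) compete, so positional isomers are likely. The phloroglucinol head is a phenolic radical trap and a probable inhibitor or co-substrate. A1 itself needs a regioselective C-acylation of 1 with a highly oxidisable polyunsaturated acyl donor.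
- Comparison: if the enzyme accepted A1, this road would be several times shorter, and the chosen plan cannot match that. The chosen plan offers instead that every regio- and stereochemical outcome is fixed by ordinary reagents and that analogues or the enantiomer follow by changing one reagent.

**Alternative 2: all-alkyne skeleton closed at C13–C14.** The cut is the propargylic C13–C14 bond. The copper acetylide of terminal alkyne A3 would displace bromide from A4 to give enetriyne A5, followed by deprotection and semihydrogenation of three triple bonds at once.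
- Merits: A4 is commercial and non-volatile, whereas enyne 25 is volatile and has to be made. No Z alkene exists before the last step, so none can isomerise on the way. The C1–C11 part could come from the same ring opening.
- Weak points: the skipped 12,15-diyne isomerises readily to allenes under base. The final hydrogenation must stop three times at the alkene, once on a conjugated enyne that tends to over-reduce and scramble. No chemoselective reagent is available, since the zinc couple touches only the conjugated alkyne.
- Comparison: the step count is similar or one lower. The chosen plan separates the reductions, with a Lindlar reduction for the isolated C6 alkyne early and the zinc couple for the conjugated C12 alkyne last, and buys the 15Z alkene in 21.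

**Alternative 3: Suzuki–Miyaura union at C11–C12.** The cut is the sp2–sp2 bond of the diene. The (E)-alkenylboronate A6 and the (Z,Z)-dienyl iodide A7 would be joined by a zerovalent palladium catalyst and mild base to give the fully silylated tetraene A8, then desilylated with fluoride.
- Merits: all four alkenes have defined geometry before the union, no reduction follows the formation of the diene, and an all-silyl protection allows one non-acidic final step. These are real advantages over a last-step reduction.
- Weak points: A7 is a volatile, light-sensitive skipped dienyl iodide. A6 requires hydroboration of a terminal alkyne next to an aryl ketone. Aryl silyl ethers flanking a ketone are labile to the aqueous base of the coupling. Silyl ethers cannot direct the lithiation that attaches the ring, so a protecting-group exchange is needed.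
- Comparison: the length is about equal. The chosen plan keeps a robust enyne until the end and relies on a reduction with a long record for (E,Z)-dienyl carbinols. Because both roads form C11–C12, a Suzuki union is retained as the fallback for the final step.

Key step: step 7

Remark on the chemistry: the (R)-enantiomer of the phosphoric acid in step 3 is taken to direct the boronate to the Re face of ynal 6, as it does with aryl and alkyl aldehydes. Should the sense be opposite, its antipode is used and nothing else changes.

## Route

Step 1
Reactants: 1 5-methoxyresorcinol (5-methoxybenzene-1,3-diol)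
Product: 2 1-methoxy-3,5-bis(methoxymethoxy)benzene
Conditions: NaH, MOMCl, DMF, 0 °C to rt
Reagents that add atoms: chloromethyl methyl ether, COCCl
Why: Williamson-type O-alkylation of both phenoxides by the hard electrophile; the acetal ethers are chosen because they direct the lithiation of step 2 by chelation and are lost in dilute acid in step 11.

Step 2
Reactants: 2 1-methoxy-3,5-bis(methoxymethoxy)benzene; 3 cyclopentanone
Product: 5 1-[2,6-bis(methoxymethoxy)-4-methoxyphenyl]cyclopentan-1-ol, via aryllithium 4 (not isolated)
Conditions: n-BuLi, THF, 0 °C; then 3, LaCl3·2LiCl, THF, −78 to 0 °C; sat. aq. NaHCO3; chromatography on Et3N-deactivated SiO2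
Reagents that add atoms: none
Why: Directed ortho-metalation places lithium on the carbon flanked by the two chelating acetal ethers in preference to the carbons next to the methoxy group; the oxophilic lanthanum salt favours 1,2-addition to the ketone over enolisation, and the buffered work-up keeps the ionisable tertiary benzylic carbinol from dehydrating.

Step 3
Reactants: 6 3-(triisopropylsilyl)propynal; 7 allenylboronic acid pinacol ester
Product: 8 (R)-1-(triisopropylsilyl)hexa-1,5-diyn-3-ol
Conditions: (R)-3,3′-bis(2,4,6-triisopropylphenyl)-1,1′-binaphthyl-2,2′-diyl hydrogen phosphate (10 mol %), 4 Å MS, toluene, −20 °C; aq. work-up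
Reagents that add atoms: none
Why: Chiral-phosphoric-acid-catalysed propargylboration of an aldehyde: the acid hydrogen-bonds to a boronate oxygen and the formyl hydrogen, and the closed six-membered transition state transfers the allenyl γ-carbon, so only the homopropargylic alcohol forms; attack on the Re face gives R at C9 because the silylalkynyl group outranks the propargyl methylene.

Step 4
Reactants: 8 (R)-1-(triisopropylsilyl)hexa-1,5-diyn-3-ol
Product: 9 (R)-tert-butyldimethyl{[1-(triisopropylsilyl)hexa-1,5-diyn-3-yl]oxy}silane
Conditions: TBSCl, imidazole, DMF, rt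
Reagents that add atoms: tert-butyldimethylsilyl chloride, CC(C)(C)[Si](C)(C)Cl
Why: Standard silylation of a secondary alcohol; the silyl ether protects the carbinol from base in step 5, from ligand exchange on iodine in step 7, and later provides the bulk that steers the hydrostannylation.

Step 5
Reactants: 9 (R)-tert-butyldimethyl{[1-(triisopropylsilyl)hexa-1,5-diyn-3-yl]oxy}silane
Product: 11 (R)-tert-butyldimethyl{[6-(phenylsulfanyl)-1-(triisopropylsilyl)hexa-1,5-diyn-3-yl]oxy}silane, via lithium acetylide 10 (not isolated)
Conditions: n-BuLi, THF, −78 °C; then PhSSPh, −78 to 0 °C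
Reagents that add atoms: diphenyl disulfide, c1ccc(SSc2ccccc2)cc1
Why: Only the terminal alkyne C–H is acidic enough for n-BuLi at −78 °C; sulfenylation of the acetylide at sulfur of the disulfide is a standard route to alkynyl sulfides, and the capped alkyne and both silyl groups are inert.

Step 6
Reactants: 11 (R)-tert-butyldimethyl{[6-(phenylsulfanyl)-1-(triisopropylsilyl)hexa-1,5-diyn-3-yl]oxy}silane
Product: 12 (R)-tert-butyldimethyl{[6-(phenylsulfonyl)-1-(triisopropylsilyl)hexa-1,5-diyn-3-yl]oxy}silane
Conditions: mCPBA (2.3 equiv), CH2Cl2, 0 °C to rt; brief aq. Na2SO3/NaHCO3 wash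
Reagents that add atoms: 3-chloroperoxybenzoic acid, OOC(=O)c1cccc(Cl)c1
Why: Peracid oxidation of sulfide through sulfoxide to sulfone; triple bonds and silyl groups are not attacked, and contact with base is kept short because the propargylic methylene of an alkynyl sulfone isomerises easily to the allene.

Step 7
Reactants: 5 1-[2,6-bis(methoxymethoxy)-4-methoxyphenyl]cyclopentan-1-ol; 12 (R)-tert-butyldimethyl{[6-(phenylsulfonyl)-1-(triisopropylsilyl)hexa-1,5-diyn-3-yl]oxy}silane
Product: 14 (R)-1-[2,6-bis(methoxymethoxy)-4-methoxyphenyl]-9-[(tert-butyldimethylsilyl)oxy]-11-(triisopropylsilyl)undeca-6,10-diyn-1-one, via alkoxybenziodoxole 13 (not isolated)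
Conditions: Ru(bpy)3(PF6)2 (2 mol %), 1-acetoxy-1,2-benziodoxol-3(1H)-one (1.0 equiv), 5 (1.5 equiv), CH2Cl2, blue LEDs, rt, Ar
Reagents that add atoms: none
Why: This is the visible-light alkoxyl-radical ring-opening alkynylation of a 1-arylcycloalkanol mediated by a benziodoxole, the closest known reaction type being the same process on simpler 1-arylcyclopentanols with alkynyl sulfones. Ligand exchange on trivalent iodine converts 5 into alkoxybenziodoxole 13, which is oxidised by the trivalent ruthenium that arises from the photoexcited divalent complex and collapses to the tertiary alkoxyl radical. β-Scission of the ring bond C1–C5, driven by formation of the aryl ketone and loss of ring strain, leaves a primary radical at C5, whereas the other β-bond would have to release an aryl radical and is not cut. The nucleophilic C5 radical adds to the sulfonyl-bearing carbon of 12 and the vinyl radical expels the phenylsulfonyl radical, which creates the C5–C6 bond and restores the triple bond at C6–C7; reduction of the sulfonyl radical by the excited catalyst closes the cycle. No ring is closed and no stereocentre is formed; C9 lies outside the radical site and its C–O bond stays intact, so the R configuration is carried over from 12. The choice between the two triple bonds of 12 is secured electronically, since only the sulfonylalkyne is an acceptor with a leaving group, and sterically by the triisopropylsilyl cap. Should the electron-rich ring be oxidised first, the arene radical cation is expected to break the same C1–C5 bond, so both pathways meet at the C5 radical. 5 is used in excess under dry conditions because the sulfinic and acetic acids set free could otherwise dehydrate the tertiary benzylic carbinol.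

Step 8
Reactants: 14 (R)-1-[2,6-bis(methoxymethoxy)-4-methoxyphenyl]-9-[(tert-butyldimethylsilyl)oxy]-11-(triisopropylsilyl)undeca-6,10-diyn-1-one
Product: 15 (R,Z)-1-[2,6-bis(methoxymethoxy)-4-methoxyphenyl]-9-[(tert-butyldimethylsilyl)oxy]-11-(triisopropylsilyl)undec-6-en-10-yn-1-one
Conditions: H2 (1 atm), Pd/CaCO3 poisoned with Pb(OAc)2 (Lindlar catalyst), quinoline, EtOAc, rt, monitored
Reagents that add atoms: none
Why: Lindlar semihydrogenation delivers both hydrogens to one face on the metal surface and stops at the alkene, giving the 6Z geometry; the second triple bond is shielded by the triisopropylsilyl group on one side and the branched silyloxy carbon on the other and should remain, and the twisted aryl ketone is not reduced.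

Step 9
Reactants: 15 (R,Z)-1-[2,6-bis(methoxymethoxy)-4-methoxyphenyl]-9-[(tert-butyldimethylsilyl)oxy]-11-(triisopropylsilyl)undec-6-en-10-yn-1-one
Product: 17 (R,Z)-1-[2,6-bis(methoxymethoxy)-4-methoxyphenyl]-9-[(tert-butyldimethylsilyl)oxy]undec-6-en-10-yn-1-one, via silver acetylide 16 (not isolated)
Conditions: AgF (1.5 equiv), MeOH/THF, rt, dark; then 1 M aq. HCl, 5 min
Reagents that add atoms: none
Why: Silver-assisted protiodesilylation of a silylalkyne: fluoride attacks the alkynyl C–Si bond as silver takes up the acetylide, which dilute acid then protonates; under these near-neutral conditions the O–Si bond of the secondary silyl ether is much less labile, so the bulky ether needed in step 10 is kept.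

Step 10
Reactants: 17 (R,Z)-1-[2,6-bis(methoxymethoxy)-4-methoxyphenyl]-9-[(tert-butyldimethylsilyl)oxy]undec-6-en-10-yn-1-one
Product: 19 (R,6Z,10E)-1-[2,6-bis(methoxymethoxy)-4-methoxyphenyl]-9-[(tert-butyldimethylsilyl)oxy]-11-iodoundeca-6,10-dien-1-one, via vinylstannane 18 (not isolated)
Conditions: Bu3SnH, PdCl2(PPh3)2 (3 mol %), THF, 0 °C to rt; then I2, CH2Cl2, 0 °C, dark
Reagents that add atoms: iodine, II
Why: Palladium-catalysed syn-hydrostannylation puts tin on the terminal carbon, away from the bulky propargylic silyl ether, and iododestannylation proceeds with retention, so the 10E iodoalkene results. This pair is preferred to hydrozirconation because Cp2Zr(H)Cl would reduce the ketone, and iodine alone at 0 °C should not iodinate the acetal-protected ring or disturb the isolated Z alkene.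

Step 11
Reactants: 19 (R,6Z,10E)-1-[2,6-bis(methoxymethoxy)-4-methoxyphenyl]-9-[(tert-butyldimethylsilyl)oxy]-11-iodoundeca-6,10-dien-1-one
Product: 20 (R,6Z,10E)-1-(2,6-dihydroxy-4-methoxyphenyl)-9-hydroxy-11-iodoundeca-6,10-dien-1-one
Conditions: HCl (1.25 M in MeOH), THF, rt
Reagents that add atoms: none
Why: Acid-catalysed acetal exchange and silyl ether methanolysis remove all three protecting groups; methanol traps the methoxymethyl cation as dimethoxymethane so that it cannot alkylate the liberated ring, and the step is placed here because the iodo-substituted allylic carbinol resists ionisation whereas the later enyne and diene carbinols would not.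

Step 12
Reactants: 21 (Z)-pent-2-en-1-ol
Product: 22 (Z)-1-bromopent-2-ene
Conditions: PBr3 (0.4 equiv), pyridine (cat.), Et2O, −20 to 0 °C
Reagents that add atoms: phosphorus tribromide, BrP(Br)Br
Why: Bromination of a primary allylic alcohol through its phosphite ester by direct displacement; the low temperature keeps the Z geometry and suppresses allylic transposition.

Step 13
Reactants: 22 (Z)-1-bromopent-2-ene; 23 ethynyltrimethylsilane
Product: 25 (Z)-hept-4-en-1-yne, via silyl enyne 24 (not isolated)
Conditions: CuI (10 mol %), n-Bu4NCl (10 mol %), K2CO3, DMF, rt; then MeOH, rt; pentane extraction, used as a solution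
Reagents that add atoms: none
Why: Copper-catalysed, carbonate-mediated alkynylation of a primary allylic bromide occurs at the unsubstituted carbon with the Z alkene retained and forms C13–C14; carbonate in methanol then cleaves the alkynyl C–Si bond in the same flask, which avoids isolating two volatile compounds.

Step 14
Reactants: 20 (R,6Z,10E)-1-(2,6-dihydroxy-4-methoxyphenyl)-9-hydroxy-11-iodoundeca-6,10-dien-1-one; 25 (Z)-hept-4-en-1-yne
Product: 26 (R,6Z,10E,15Z)-1-(2,6-dihydroxy-4-methoxyphenyl)-9-hydroxyoctadeca-6,10,15-trien-12-yn-1-one
Conditions: Pd(PPh3)4 (5 mol %), CuI (10 mol %), Et2NH, THF (degassed), rt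
Reagents that add atoms: none
Why: Sonogashira coupling forms C11–C12; oxidative addition of zerovalent palladium into the C–I bond and reductive elimination both proceed with retention, so 10E is kept, and the amine medium tolerates the free phenols and carbinol without touching C9.

Step 15
Reactants: 26 (R,6Z,10E,15Z)-1-(2,6-dihydroxy-4-methoxyphenyl)-9-hydroxyoctadeca-6,10,15-trien-12-yn-1-one
Product: 27 (R,6Z,10E,12Z,15Z)-1-(2,6-dihydroxy-4-methoxyphenyl)-9-hydroxyoctadeca-6,10,12,15-tetraen-1-one
Conditions: Zn dust activated with Cu(OAc)2 and AgNO3, MeOH/H2O (1:1), rt to 40 °C, dark, Ar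
Reagents that add atoms: none
Why: Boland reduction: the zinc couple reduces only the conjugated triple bond, with syn delivery of two hydrogens from the protic medium, so the 10-en-12-yne becomes the (10E,12Z)-diene; isolated alkenes, the aryl ketone and the phenols are left alone, the free C9 hydroxyl is tolerated, and the neutral medium spares the dienyl carbinol.

## Compound list

1 | 5-methoxyresorcinol (5-methoxybenzene-1,3-diol) | COc1cc(O)cc(O)c1 | starting material
2 | 1-methoxy-3,5-bis(methoxymethoxy)benzene | COCOc1cc(OC)cc(OCOC)c1 | intermediate
3 | cyclopentanone | O=C1CCCC1 | starting material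
4 | [2,6-bis(methoxymethoxy)-4-methoxyphenyl]lithium (formed in the flask) | [Li]c1c(OCOC)cc(OC)cc1OCOC | intermediate
5 | 1-[2,6-bis(methoxymethoxy)-4-methoxyphenyl]cyclopentan-1-ol | OC1(CCCC1)c1c(OCOC)cc(OC)cc1OCOC | intermediate
6 | 3-(triisopropylsilyl)propynal | CC(C)[Si](C(C)C)(C(C)C)C#CC=O | starting material
7 | allenylboronic acid pinacol ester | C=C=CB1OC(C)(C)C(C)(C)O1 | starting material
8 | (R)-1-(triisopropylsilyl)hexa-1,5-diyn-3-ol | CC(C)[Si](C(C)C)(C(C)C)C#C[C@H](O)CC#C | intermediate
9 | (R)-tert-butyldimethyl{[1-(triisopropylsilyl)hexa-1,5-diyn-3-yl]oxy}silane | CC(C)[Si](C(C)C)(C(C)C)C#C[C@H](O[Si](C)(C)C(C)(C)C)CC#C | intermediate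
10 | {(R)-4-[(tert-butyldimethylsilyl)oxy]-6-(triisopropylsilyl)hexa-1,5-diyn-1-yl}lithium (formed in the flask) | CC(C)[Si](C(C)C)(C(C)C)C#C[C@H](O[Si](C)(C)C(C)(C)C)CC#C[Li] | intermediate
11 | (R)-tert-butyldimethyl{[6-(phenylsulfanyl)-1-(triisopropylsilyl)hexa-1,5-diyn-3-yl]oxy}silane | CC(C)[Si](C(C)C)(C(C)C)C#C[C@H](O[Si](C)(C)C(C)(C)C)CC#CSc1ccccc1 | intermediate
12 | (R)-tert-butyldimethyl{[6-(phenylsulfonyl)-1-(triisopropylsilyl)hexa-1,5-diyn-3-yl]oxy}silane | CC(C)[Si](C(C)C)(C(C)C)C#C[C@H](O[Si](C)(C)C(C)(C)C)CC#CS(=O)(=O)c1ccccc1 | intermediate
13 | 1-({1-[2,6-bis(methoxymethoxy)-4-methoxyphenyl]cyclopentyl}oxy)-1,2-benziodoxol-3(1H)-one (formed in the flask) | O=C1OI(OC2(CCCC2)c3c(OCOC)cc(OC)cc3OCOC)c4ccccc14 | intermediate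
14 | (R)-1-[2,6-bis(methoxymethoxy)-4-methoxyphenyl]-9-[(tert-butyldimethylsilyl)oxy]-11-(triisopropylsilyl)undeca-6,10-diyn-1-one | CC(C)[Si](C(C)C)(C(C)C)C#C[C@H](O[Si](C)(C)C(C)(C)C)CC#CCCCCC(=O)c1c(OCOC)cc(OC)cc1OCOC | intermediate
15 | (R,Z)-1-[2,6-bis(methoxymethoxy)-4-methoxyphenyl]-9-[(tert-butyldimethylsilyl)oxy]-11-(triisopropylsilyl)undec-6-en-10-yn-1-one | CC(C)[Si](C(C)C)(C(C)C)C#C[C@H](O[Si](C)(C)C(C)(C)C)C/C=C\CCCCC(=O)c1c(OCOC)cc(OC)cc1OCOC | intermediate
16 | {(R,Z)-11-[2,6-bis(methoxymethoxy)-4-methoxyphenyl]-3-[(tert-butyldimethylsilyl)oxy]-11-oxoundec-5-en-1-yn-1-yl}silver (formed in the flask) | [Ag]C#C[C@H](O[Si](C)(C)C(C)(C)C)C/C=C\CCCCC(=O)c1c(OCOC)cc(OC)cc1OCOC | intermediate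
17 | (R,Z)-1-[2,6-bis(methoxymethoxy)-4-methoxyphenyl]-9-[(tert-butyldimethylsilyl)oxy]undec-6-en-10-yn-1-one | C#C[C@H](O[Si](C)(C)C(C)(C)C)C/C=C\CCCCC(=O)c1c(OCOC)cc(OC)cc1OCOC | intermediate
18 | (R,6Z,10E)-1-[2,6-bis(methoxymethoxy)-4-methoxyphenyl]-9-[(tert-butyldimethylsilyl)oxy]-11-(tributylstannyl)undeca-6,10-dien-1-one (formed in the flask) | CCCC[Sn](CCCC)(CCCC)/C=C/[C@H](O[Si](C)(C)C(C)(C)C)C/C=C\CCCCC(=O)c1c(OCOC)cc(OC)cc1OCOC | intermediate
19 | (R,6Z,10E)-1-[2,6-bis(methoxymethoxy)-4-methoxyphenyl]-9-[(tert-butyldimethylsilyl)oxy]-11-iodoundeca-6,10-dien-1-one | I/C=C/[C@H](O[Si](C)(C)C(C)(C)C)C/C=C\CCCCC(=O)c1c(OCOC)cc(OC)cc1OCOC | intermediate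
20 | (R,6Z,10E)-1-(2,6-dihydroxy-4-methoxyphenyl)-9-hydroxy-11-iodoundeca-6,10-dien-1-one | I/C=C/[C@H](O)C/C=C\CCCCC(=O)c1c(O)cc(OC)cc1O | intermediate
21 | (Z)-pent-2-en-1-ol | CC/C=C\CO | starting material
22 | (Z)-1-bromopent-2-ene | CC/C=C\CBr | intermediate
23 | ethynyltrimethylsilane | C#C[Si](C)(C)C | starting material
24 | (Z)-hept-4-en-1-yn-1-yltrimethylsilane (formed in the flask) | CC/C=C\CC#C[Si](C)(C)C | intermediate
25 | (Z)-hept-4-en-1-yne | CC/C=C\CC#C | intermediate
26 | (R,6Z,10E,15Z)-1-(2,6-dihydroxy-4-methoxyphenyl)-9-hydroxyoctadeca-6,10,15-trien-12-yn-1-one | CC/C=C\CC#C/C=C/[C@H](O)C/C=C\CCCCC(=O)c1c(O)cc(OC)cc1O | intermediate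
27 | (R,6Z,10E,12Z,15Z)-1-(2,6-dihydroxy-4-methoxyphenyl)-9-hydroxyoctadeca-6,10,12,15-tetraen-1-one | CC/C=C\C/C=C\C=C\[C@H](O)C/C=C\CCCCC(=O)c1c(O)cc(OC)cc1O | target

## Step count and points of risk

Total: 15 steps. Longest linear sequence: 11 steps (steps 3–11, 14 and 15, from 6 and 7). The carbinol branch (steps 1–2) and the tail branch (steps 12–13) are two steps each.

**Step 7 (key step).**
- Risk: ligand exchange at the crowded, doubly ortho-substituted tertiary hydroxyl may be slow. The sulfinic and acetic acids set free may dehydrate the carbinol to the arylcyclopentene. Hydrogen transfer from a methoxymethyl methylene to the alkoxyl radical may compete with β-scission.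
- Fallback: it sets out from aryllithium 4 (generated from 2 as in step 2) and alkyne 9, and rejoins the route at 14. 5-Bromopentanoyl chloride and N,O-dimethylhydroxylamine hydrochloride give 5-bromo-N-methoxy-N-methylpentanamide F1. Acylation of 4 with it at −78 °C stops at the ketone and gives 5-bromo-1-[2,6-bis(methoxymethoxy)-4-methoxyphenyl]pentan-1-one F2. Its primary C–Br bond is then coupled with the terminal alkyne of 9 in a Sonogashira coupling of unactivated alkyl bromides ([(π-allyl)PdCl]2, 1,3-bis(1-adamantyl)imidazolium chloride, CuI, Cs2CO3, DMF/Et2O, 45 °C). This forms the same C5–C6 bond by a polar, metal-catalysed path and gives 14.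

**Step 2.**
- Risk: partial lithiation at a carbon next to the methoxy group, enolisation of cyclopentanone by the hindered aryllithium, and acid-promoted loss of water from 5 during purification.
- Fallback: it sets out from 2 and returns at 5. Aryllithium 4 is quenched with methyl chloroformate to give methyl 2,6-bis(methoxymethoxy)-4-methoxybenzoate F3, a stable ester from which any regioisomer can be separated without risk. Double addition of BrMg(CH2)4MgBr (from 1,4-dibromobutane and magnesium) to the ester closes the cyclopentanol 5. No enolisable ketone is involved.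

**Step 3.**
- Risk: uncatalysed addition of the boronate to the reactive ynal may erode the enantiomeric purity, and the slim alkynyl substituent may be poorly differentiated by the catalyst.
- Fallback: it sets out from 6 and returns at 9, with stoichiometric reagent control.
  - Brown allylation with B-allyldiisopinocampheylborane made from (+)-B-methoxydiisopinocampheylborane and allylmagnesium bromide (the series that attacks the Re face), followed by oxidative work-up, gives (R)-1-(triisopropylsilyl)hex-5-en-1-yn-3-ol F4.
  - Silylation as in step 4 gives (R)-tert-butyldimethyl{[1-(triisopropylsilyl)hex-5-en-1-yn-3-yl]oxy}silane F5.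
  - Ozonolysis of the terminal alkene (O3, CH2Cl2/MeOH, −78 °C, indicator-controlled; Me2S) gives (R)-3-[(tert-butyldimethylsilyl)oxy]-5-(triisopropylsilyl)pent-4-ynal F6.
  - Ohira–Bestmann homologation (dimethyl (1-diazo-2-oxopropyl)phosphonate, K2CO3, MeOH) converts the aldehyde into the terminal alkyne 9.

**Step 9.**
- Risk: concurrent cleavage of the secondary silyl ether, or incomplete protonation of the silver acetylide.
- Fallback: it sets out from 15 and returns at 17. Both silyl groups are removed deliberately with Bu4NF in THF to give (R,Z)-1-[2,6-bis(methoxymethoxy)-4-methoxyphenyl]-9-hydroxyundec-6-en-10-yn-1-one F7. The carbinol is then silylated again with TBSCl and imidazole, which leaves the terminal alkyne C–H untouched, to give 17.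

**Step 15.**
- Risk: over-reduction of the diene, stalling of the reduction through chelation of zinc ions by the ortho-hydroxyaryl ketone, or erosion of the E,Z geometry on prolonged contact.
- Fallback: it sets out from 20 and 25 and returns at 27, with no reduction after the diene is formed. Rhodium-catalysed trans-hydroboration of 25 ([Rh(cod)Cl]2, P(i-Pr)3, Et3N, pinacolborane, cyclohexane, rt) gives 2-[(1Z,4Z)-hepta-1,4-dien-1-yl]-4,4,5,5-tetramethyl-1,3,2-dioxaborolane F8. Suzuki–Miyaura coupling of F8 with iodoalkene 20 (Pd(PPh3)4, aq. K3PO4, THF, rt) proceeds with retention at both alkenes and gives 27 directly.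

## Further compounds

F1 | step 7 | 5-bromo-N-methoxy-N-methylpentanamide | CON(C)C(=O)CCCCBr
F2 | step 7 | 5-bromo-1-[2,6-bis(methoxymethoxy)-4-methoxyphenyl]pentan-1-one | COCOc1cc(OC)cc(OCOC)c1C(=O)CCCCBr
F3 | step 2 | methyl 2,6-bis(methoxymethoxy)-4-methoxybenzoate | COC(=O)c1c(OCOC)cc(OC)cc1OCOC
F4 | step 3 | (R)-1-(triisopropylsilyl)hex-5-en-1-yn-3-ol | CC(C)[Si](C(C)C)(C(C)C)C#C[C@H](O)CC=C
F5 | step 3 | (R)-tert-butyldimethyl{[1-(triisopropylsilyl)hex-5-en-1-yn-3-yl]oxy}silane | CC(C)[Si](C(C)C)(C(C)C)C#C[C@H](O[Si](C)(C)C(C)(C)C)CC=C
F6 | step 3 | (R)-3-[(tert-butyldimethylsilyl)oxy]-5-(triisopropylsilyl)pent-4-ynal | CC(C)[Si](C(C)C)(C(C)C)C#C[C@H](O[Si](C)(C)C(C)(C)C)CC=O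
F7 | step 9 | (R,Z)-1-[2,6-bis(methoxymethoxy)-4-methoxyphenyl]-9-hydroxyundec-6-en-10-yn-1-one | C#C[C@H](O)C/C=C\CCCCC(=O)c1c(OCOC)cc(OC)cc1OCOC
F8 | step 15 | 2-[(1Z,4Z)-hepta-1,4-dien-1-yl]-4,4,5,5-tetramethyl-1,3,2-dioxaborolane | CC/C=C\C/C=C\B1OC(C)(C)C(C)(C)O1
A1 | alternative 1 | (6Z,9Z,12Z,15Z)-1-(2,6-dihydroxy-4-methoxyphenyl)octadeca-6,9,12,15-tetraen-1-one | CC/C=C\C/C=C\C/C=C\C/C=C\CCCCC(=O)c1c(O)cc(OC)cc1O
A2 | alternative 1 | (R,6Z,10E,12Z,15Z)-1-(2,6-dihydroxy-4-methoxyphenyl)-9-hydroperoxyoctadeca-6,10,12,15-tetraen-1-one | CC/C=C\C/C=C\C=C\[C@H](OO)C/C=C\CCCCC(=O)c1c(O)cc(OC)cc1O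
A3 | alternative 2 | (R,E)-1-[2,6-bis(methoxymethoxy)-4-methoxyphenyl]-9-[(tert-butyldimethylsilyl)oxy]tridec-10-ene-6,12-diyn-1-one | C#C/C=C/[C@H](O[Si](C)(C)C(C)(C)C)CC#CCCCCC(=O)c1c(OCOC)cc(OC)cc1OCOC
A4 | alternative 2 | 1-bromopent-2-yne | CCC#CCBr
A5 | alternative 2 | (R,E)-1-[2,6-bis(methoxymethoxy)-4-methoxyphenyl]-9-[(tert-butyldimethylsilyl)oxy]octadec-10-ene-6,12,15-triyn-1-one | CCC#CCC#C/C=C/[C@H](O[Si](C)(C)C(C)(C)C)CC#CCCCCC(=O)c1c(OCOC)cc(OC)cc1OCOC
A6 | alternative 3 | (R,6Z,10E)-1-[2,6-bis(tert-butyldimethylsilyloxy)-4-methoxyphenyl]-9-(tert-butyldimethylsilyloxy)-11-(4,4,5,5-tetramethyl-1,3,2-dioxaborolan-2-yl)undeca-6,10-dien-1-one | CC1(C)OB(/C=C/[C@H](O[Si](C)(C)C(C)(C)C)C/C=C\CCCCC(=O)c2c(O[Si](C)(C)C(C)(C)C)cc(OC)cc2O[Si](C)(C)C(C)(C)C)OC1(C)C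
A7 | alternative 3 | (1Z,4Z)-1-iodohepta-1,4-diene | CC/C=C\C/C=C\I
A8 | alternative 3 | (R,6Z,10E,12Z,15Z)-1-[2,6-bis(tert-butyldimethylsilyloxy)-4-methoxyphenyl]-9-(tert-butyldimethylsilyloxy)octadeca-6,10,12,15-tetraen-1-one | CC/C=C\C/C=C\C=C\[C@H](O[Si](C)(C)C(C)(C)C)C/C=C\CCCCC(=O)c1c(O[Si](C)(C)C(C)(C)C)cc(OC)cc1O[Si](C)(C)C(C)(C)C
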